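(The numbers in the tables stem from a simulated flask from invented constants, and the scatter is random.)

- Temperature runs from −5 °C in summer through 20 °C in spring to 45 °C in autumn, while each flask gets 25 d and the same charges.

| flask | substrate | reagent | free catalyst | temperature | remark | time |
|---|---|---|---|---|---|---|
| eta | 0.28 M | 0.80 equiv | 0.1 mol% | 8 °C | run made earlier |  |
| gamma | 0.44 M | 0.80 equiv | 0.1 mol% | 35 °C | run made earlier |  |
| epsilon | 0.20 M | 0.80 equiv | 0.15 mol% | 8 °C | run made earlier |  |
| summer | 0.20 M | 0.800 equiv | 0.1 mol% | −5 °C |  | 25 d |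
| autumn | 0.20 M | 0.800 equiv | 0.1 mol% | 45 °C |  | 25 d |
| spring | 0.20 M | 0.800 equiv | 0.1 mol% | 20 °C |  | 25 d |

- eta (time / d: target / %, substrate / %): 1.25: 29.9, 69.3; 2.00: 45.5, 55.3; 3.00: 63.9, 38.1; 4.00: 74.7, 25.1; 6.00: 81.1, 20.3; 10.0: 79.1, 19.4; 15.0: 79.9, 19.7
- gamma (time / d: target / %, substrate / %): 0.250: 56.1, 43.7; 0.625: 77.1, 23.4; 1.04: 78.0, 21.6; 1.67: 80.0, 20.2; 3.00: 81.1, 18.6; 4.00: 80.3, 19.3
- epsilon (time / d: target / %, substrate / %): 1.25: 38.2, 62.3; 2.50: 62.2, 34.5; 4.00: 79.5, 21.0; 8.00: 80.2, 19.7; 15.0: 80.6, 17.1

(each reading ± 1 percentage point)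

1. the best flask by amount of target, in percent of the substrate charged; "all alike" if 1.5 percentage points covers them all (summer / autumn / spring / all alike)
2. amount of target at the end, in percent of the substrate charged, summer
3. amount of target at the end, in percent of the substrate charged, autumn
4. amount of target at the end, in percent of the substrate charged, spring

- the numbers in the tables scatter with a standard deviation of 1 percentage point

- I carry the ceiling, 80.0%: the percent of target that the smaller charge allows at one reagent per target. Here the reagent is the limiting reagent.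
- A second way to that number uses no charge: the 8 plateau readings of eta, gamma and epsilon average 80.3%. That stands 0.30 points from the ceiling, with 1 point of scatter on one reading, and those plateaus span 8 °C to 35 °C, so I trust the ceiling.
- The catalyst is the small correction: if each catalyst holds one substrate at a time, it holds back at most its own loading, 0.1 mol% of the substrate, which is less than the margin of 1.5 points. So I expect a finished flask of these 3 between 79.9% and 80.0%.
- Whether each flask finishes is a question of time. Turnover per catalyst reads 228 d⁻¹ in eta at [substrate] = 0.28 M with 0.1 mol% and 204 d⁻¹ in epsilon at [substrate] = 0.20 M with 0.15 mol%, so I treat it as roughly the same for these two charges.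
- At the eta rate, I reckon that a flask at 0.1 mol% reaches the ceiling in 3.52 d, well inside 25 d, and spring and autumn are warmer than eta.
- Gamma reads 2240 d⁻¹ at [substrate] = 0.44 M. Taking its whole factor over eta as temperature, although [substrate] differs too, and carrying the same factor per degree down to summer gives 75.6 d⁻¹, so I reckon that summer stops after about 10.6 d.
- The forecast says 79.5% for summer, 80% for autumn, 80% for spring, and all alike, with summer “finished in roughly 14–18 days, still inside 25 days”. Its time and my 10.6 d differ, but both stand inside 25 d.
- The simulation gives 80.0% in summer, 79.9% in autumn and 79.9% in spring: all alike.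

    reagent + free catalyst → catalyst intermediate A (k = 3230 L mol⁻¹ h⁻¹, Ea = 36.0 kJ mol⁻¹)
    free catalyst ⇌ dormant form (K = 0.340, k = 0.00658 h⁻¹, Ea = 112 kJ mol⁻¹, ΔH = −16.0 kJ mol⁻¹)
    catalyst intermediate B ⇌ free catalyst + target (K = 0.0781 M, k = 58.6 h⁻¹, Ea = 72.0 kJ mol⁻¹, ΔH = −27.0 kJ mol⁻¹)
    substrate + catalyst intermediate A → catalyst intermediate B (k = 316 L mol⁻¹ h⁻¹, Ea = 55.0 kJ mol⁻¹)
    (constants at 20 °C)

- In autumn, the ceiling less catalyst intermediate B, which is 80.2% of the catalyst charged, makes 79.9%. A neighbour of spring, the same flask with 0.480 equiv of reagent, has a ceiling of 48.0% and ends at 48.0%, with 52% of its substrate left. Summer holds 61.3% target at 12.5 d, later than my 10.6 d, so my stop came too early. Ten times the time leaves target at 80.0% in summer, 79.9% in autumn and 79.9% in spring. In summer the dormant form still climbs, from 0.930% of the catalyst charged at 25.0 d to 17.8% at 250 d.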